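**Retrosynthetic overview**

1. The two phenols are unmasked last from a bis(benzyl ether). Before that, the pyranone (ring B) is cut at C4a–C4 and O2–C3, giving a diarylmethane benzoic acid and the acetyl sulfoxonium ylide MeC(O)CH=S(O)Me2.
2. Feature used: in ring A the carboxyl-bearing carbon C8a has two ortho neighbours, C8 (blocked by OMe) and C4a (C–H), so a carboxylate-bound metal can reach C4a only. C1 and O2 come from the carboxyl group; C3, C4 and the 3-methyl group come from the ylide.
3. The C5–CH2 bond is cut next (Negishi coupling): ring A as methyl 4-(benzyloxy)-5-bromo-2-methoxybenzoate, ring C as a benzylic zinc chloride.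
4. Ring C (OMe ortho, OH para and CH2OMe ortho to the benzylic carbon) is traced to 4-methoxy-6-methyl-2-pyrone, acylated at its methyl group with a methoxyacetyl unit and recyclised by base (ring opening, aldol closure).
5. Order of ring formation: ring C (carbocycle from the pyrone), ring A bought as the benzoate, ring B last.

Key step: step 11

Remark on the chemistry: the target has no stereocentre and no stereogenic double bond, so no stereocontrol is needed. Isocoumarin numbering (C1, O2, C3, C4, C4a, C5 to C8, C8a) is used for rings A and B throughout.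

**Route**

Step 1
Reactants: 1 4-methoxy-6-methyl-2H-pyran-2-one; 2 N,2-dimethoxy-N-methylacetamide
Product: 3 4-methoxy-6-(3-methoxy-2-oxopropyl)-2H-pyran-2-one
Conditions: LiN(iPr)2 (1.1 equiv), THF, −78 °C; then 2, −78 → 0 °C; 1 M HCl
Reagents that add atoms: none
Why: Vinylogous deprotonation of the C6 methyl group followed by a Weinreb ketone synthesis; the chelated tetrahedral adduct should hold until the quench, so one equivalent of base suffices and neither over-addition nor enolisation of an ester-type partner by spare base can interfere.

Step 2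
Reactants: 3 4-methoxy-6-(3-methoxy-2-oxopropyl)-2H-pyran-2-one
Product: 5 4-hydroxy-2-methoxy-6-(methoxymethyl)benzoic acid, via open-chain diketo acid 4 (not isolated)
Conditions: 2 M aq. KOH, 25 → 50 °C; then 2 M HCl, 0 °C, pH 3
Reagents that add atoms: potassium hydroxide (its oxygen ends in the carboxyl group), [K+].[OH-]
Why: Polyketide-type pyrone recyclisation: hydroxide opens the lactone to the carboxylate of 4, which cannot close in the Claisen mode, so intramolecular aldol condensation of C2 onto the C7 ketone and loss of water should give the benzoic acid with the enol ether methyl kept ortho to the carboxyl group and the free phenol para to it.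

Step 3
Reactants: 5 4-hydroxy-2-methoxy-6-(methoxymethyl)benzoic acid
Product: 6 benzyl 4-(benzyloxy)-2-methoxy-6-(methoxymethyl)benzoate
Conditions: BnBr (2.3 equiv), K2CO3, DMF, rt
Reagents that add atoms: benzyl bromide, BrCc1ccccc1
Why: Double O-alkylation (Williamson type, SN2 at benzyl bromide) of the phenoxide and the hindered carboxylate masks the phenol and turns the decarboxylation-prone acid into a stable ester in one operation.

Step 4
Reactants: 6 benzyl 4-(benzyloxy)-2-methoxy-6-(methoxymethyl)benzoate
Product: 7 [4-(benzyloxy)-2-methoxy-6-(methoxymethyl)phenyl]methanol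
Conditions: LiAlH4, THF, 0 °C → 40 °C; aqueous work-up
Reagents that add atoms: none
Why: Hydride reduction of the ester to the primary alcohol; LiAlH4 is chosen because the carbonyl group has two ortho substituents, and aryl benzyl, aryl methyl and benzylic methyl ethers are inert to it.

Step 5
Reactants: 7 [4-(benzyloxy)-2-methoxy-6-(methoxymethyl)phenyl]methanol
Product: 9 5-(benzyloxy)-2-(chloromethyl)-1-methoxy-3-(methoxymethyl)benzene, via benzylic mesylate 8 (not isolated)
Conditions: MsCl, Et3N, CH2Cl2, 0 °C → rt; cold aqueous wash, used crude at once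
Reagents that add atoms: methanesulfonyl chloride, CS(=O)(=O)Cl
Why: Mesylation followed by in situ nucleophilic displacement by the released chloride: the ortho and para alkoxy groups make 8 very reactive, the amine keeps the medium acid-free so that Friedel–Crafts self-alkylation is held back, and the chloride is preferred to the bromide because it keeps better and gives less Wurtz coupling on zinc.

Step 6
Reactants: 10 methyl 4-hydroxy-2-methoxybenzoate
Product: 11 methyl 5-bromo-4-hydroxy-2-methoxybenzoate
Conditions: NBS (1.0 equiv), MeCN, 0 °C → rt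
Reagents that add atoms: N-bromosuccinimide, O=C1CCC(=O)N1Br
Why: Electrophilic aromatic bromination: C5 is ortho to the free phenol, para to the methoxy group and open, whereas the equally activated C3 is wedged between two oxygen substituents, so monobromination should go to C5.

Step 7
Reactants: 11 methyl 5-bromo-4-hydroxy-2-methoxybenzoate
Product: 12 methyl 4-(benzyloxy)-5-bromo-2-methoxybenzoate
Conditions: BnBr, K2CO3, DMF, 50 °C
Reagents that add atoms: benzyl bromide, BrCc1ccccc1
Why: Williamson ether synthesis on the phenoxide; the aryl bromide and the methyl ester are inert to K2CO3 under these conditions.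

Step 8
Reactants: 9 5-(benzyloxy)-2-(chloromethyl)-1-methoxy-3-(methoxymethyl)benzene; 12 methyl 4-(benzyloxy)-5-bromo-2-methoxybenzoate
Product: 14 methyl 4-(benzyloxy)-5-{[4-(benzyloxy)-2-methoxy-6-(methoxymethyl)phenyl]methyl}-2-methoxybenzoate, via benzylic zinc chloride 13 (not isolated)
Conditions: Zn dust, LiCl, THF, 25 °C; then 12, Pd(OAc)2 (2 mol %), SPhos (4 mol %), THF, 25 → 50 °C
Reagents that add atoms: zinc (held only in intermediate 13), [Zn]
Why: LiCl-mediated zinc insertion into the benzylic C–Cl bond followed by Negishi coupling (oxidative addition of zerovalent palladium into C5–Br, transmetalation, reductive elimination): the organozinc tolerates the ester and ethers, methoxide is too poor a leaving group for 1,4-elimination from the covalent C–Zn bond, and the bulky electron-rich biarylphosphine handles the electron-rich ortho-substituted bromide.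

Step 9
Reactants: 14 methyl 4-(benzyloxy)-5-{[4-(benzyloxy)-2-methoxy-6-(methoxymethyl)phenyl]methyl}-2-methoxybenzoate
Product: 15 4-(benzyloxy)-5-{[4-(benzyloxy)-2-methoxy-6-(methoxymethyl)phenyl]methyl}-2-methoxybenzoic acid
Conditions: LiOH, THF/MeOH/H2O, 50 °C; then 1 M HCl, 0 °C, pH 3
Reagents that add atoms: lithium hydroxide, [Li+].[OH-]
Why: Saponification (acyl–oxygen cleavage) of an ester with only one ortho substituent; all the ether groups are inert to hydroxide.

Step 10
Reactants: 16 trimethylsulfoxonium iodide; 17 acetic anhydride
Product: 19 1-[dimethyl(oxo)-λ6-sulfanylidene]propan-2-one, via dimethylsulfoxonium methylide 18 (not isolated)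
Conditions: 16 (2.5 equiv), KOtBu (2.5 equiv), THF, reflux; then 17 (1.0 equiv), 0 °C → rt
Reagents that add atoms: none
Why: Deprotonation gives the Corey–Chaykovsky methylide 18, and its C-acylation by the anhydride gives a β-keto sulfoxonium salt that a second equivalent of 18 deprotonates to the stabilised ylide 19 (acylation of a sulfur ylide).

Step 11
Reactants: 15 4-(benzyloxy)-5-{[4-(benzyloxy)-2-methoxy-6-(methoxymethyl)phenyl]methyl}-2-methoxybenzoic acid; 19 1-[dimethyl(oxo)-λ6-sulfanylidene]propan-2-one
Product: 21 6-(benzyloxy)-5-{[4-(benzyloxy)-2-methoxy-6-(methoxymethyl)phenyl]methyl}-8-methoxy-3-methyl-1H-isochromen-1-one, via keto acid 20 (not isolated)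
Conditions: [Cp*RhCl2]2 (5 mol %), AgSbF6 (20 mol %), NaOAc (1.0 equiv), 19 (2.0 equiv, in portions), ClCH2CH2Cl, 100 °C, sealed tube
Reagents that add atoms: none
Why: Acetate-assisted concerted metalation–deprotonation by the cationic Cp*Rh complex of trivalent rhodium, held by the carboxylate of 15, gives a five-membered rhodacycle at C4a; ylide 19 binds through carbon, loses DMSO to give a rhodium carbene, and migratory insertion of the aryl group followed by protonolysis forms C4a–C4 and releases keto acid 20 without any external oxidant. The closest known reaction type is the [Cp*RhCl2]2- or [Ru(p-cymene)Cl2]2-catalysed annulation of benzoic acids with α-carbonyl sulfoxonium ylides to 3-substituted isocoumarins, so the step applies known chemistry to a new acid. Ring B closes in the same pot by 6-exo-trig attack of a carboxyl oxygen (the future O2) on the ketone carbon C3, and the hemiketal loses water, the former ketone oxygen leaving, to set the C3–C4 double bond. No stereocentre is formed. The step needs site selectivity and a preference for C–H functionalisation over O-alkylation of the carboxylate: the C8 methoxy group blocks the second ortho position so that only C4a–H lies within reach of the bound metal, ring C and the benzyl groups carry no comparable directing group, and portionwise addition of 19 with NaOAc as buffer keeps the protonated ylide scarce. The ylide also fixes the 3-methyl, 4-unsubstituted pattern, but the site is flanked by the C5 benzylic substituent, so a high catalyst loading and a long reaction time are planned.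

Step 12
Reactants: 21 6-(benzyloxy)-5-{[4-(benzyloxy)-2-methoxy-6-(methoxymethyl)phenyl]methyl}-8-methoxy-3-methyl-1H-isochromen-1-one
Product: 22 6-hydroxy-5-{[4-hydroxy-2-methoxy-6-(methoxymethyl)phenyl]methyl}-8-methoxy-3-methyl-1H-isochromen-1-one
Conditions: H2 (1 atm), 10% Pd/C, EtOAc, rt, stopped after uptake of two equivalents of H2
Reagents that add atoms: none
Why: Catalytic hydrogenolysis: the two unhindered PhCH2–OAr bonds (phenol leaving groups) should be cleaved well before the crowded ring C ArCH2–OMe bond (alcohol leaving group, ortho-substituted arene that binds poorly to the metal surface) and before the trisubstituted conjugated C3–C4 double bond, provided a neutral aprotic solvent is used and the uptake is watched.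

**Compound list**

1 | 4-methoxy-6-methyl-2H-pyran-2-one | COc1cc(C)oc(=O)c1 | starting material
2 | N,2-dimethoxy-N-methylacetamide | COCC(=O)N(C)OC | starting material
3 | 4-methoxy-6-(3-methoxy-2-oxopropyl)-2H-pyran-2-one | COCC(=O)Cc1cc(OC)cc(=O)o1 | intermediate
4 | (E)-3,8-dimethoxy-5,7-dioxooct-2-enoic acid (present as its salt, not isolated) | COCC(=O)CC(=O)C/C(OC)=C\C(=O)O | intermediate
5 | 4-hydroxy-2-methoxy-6-(methoxymethyl)benzoic acid | COCc1cc(O)cc(OC)c1C(=O)O | intermediate
6 | benzyl 4-(benzyloxy)-2-methoxy-6-(methoxymethyl)benzoate | COCc1cc(OCc2ccccc2)cc(OC)c1C(=O)OCc1ccccc1 | intermediate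
7 | [4-(benzyloxy)-2-methoxy-6-(methoxymethyl)phenyl]methanol | COCc1cc(OCc2ccccc2)cc(OC)c1CO | intermediate
8 | [4-(benzyloxy)-2-methoxy-6-(methoxymethyl)phenyl]methyl methanesulfonate (not isolated) | COCc1cc(OCc2ccccc2)cc(OC)c1COS(C)(=O)=O | intermediate
9 | 5-(benzyloxy)-2-(chloromethyl)-1-methoxy-3-(methoxymethyl)benzene | COCc1cc(OCc2ccccc2)cc(OC)c1CCl | intermediate
10 | methyl 4-hydroxy-2-methoxybenzoate | COC(=O)c1ccc(O)cc1OC | starting material
11 | methyl 5-bromo-4-hydroxy-2-methoxybenzoate | COC(=O)c1cc(Br)c(O)cc1OC | intermediate
12 | methyl 4-(benzyloxy)-5-bromo-2-methoxybenzoate | COC(=O)c1cc(Br)c(OCc2ccccc2)cc1OC | intermediate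
13 | {[4-(benzyloxy)-2-methoxy-6-(methoxymethyl)phenyl]methyl}zinc chloride (not isolated) | COCc1cc(OCc2ccccc2)cc(OC)c1C[Zn]Cl | intermediate
14 | methyl 4-(benzyloxy)-5-{[4-(benzyloxy)-2-methoxy-6-(methoxymethyl)phenyl]methyl}-2-methoxybenzoate | COCc1cc(OCc2ccccc2)cc(OC)c1Cc1cc(C(=O)OC)c(OC)cc1OCc1ccccc1 | intermediate
15 | 4-(benzyloxy)-5-{[4-(benzyloxy)-2-methoxy-6-(methoxymethyl)phenyl]methyl}-2-methoxybenzoic acid | COCc1cc(OCc2ccccc2)cc(OC)c1Cc1cc(C(=O)O)c(OC)cc1OCc1ccccc1 | intermediate
16 | trimethylsulfoxonium iodide | C[S+](C)(C)=O.[I-] | starting material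
17 | acetic anhydride | CC(=O)OC(C)=O | starting material
18 | dimethylsulfoxonium methylide (not isolated) | C=S(C)(C)=O | intermediate
19 | 1-[dimethyl(oxo)-λ6-sulfanylidene]propan-2-one | CC(=O)C=S(C)(C)=O | intermediate
20 | 4-(benzyloxy)-3-{[4-(benzyloxy)-2-methoxy-6-(methoxymethyl)phenyl]methyl}-6-methoxy-2-(2-oxopropyl)benzoic acid (not isolated) | COCc1cc(OCc2ccccc2)cc(OC)c1Cc1c(CC(C)=O)c(C(=O)O)c(OC)cc1OCc1ccccc1 | intermediate
21 | 6-(benzyloxy)-5-{[4-(benzyloxy)-2-methoxy-6-(methoxymethyl)phenyl]methyl}-8-methoxy-3-methyl-1H-isochromen-1-one | COCc1cc(OCc2ccccc2)cc(OC)c1Cc1c(OCc2ccccc2)cc(OC)c2c(=O)oc(C)cc12 | intermediate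
22 | 6-hydroxy-5-{[4-hydroxy-2-methoxy-6-(methoxymethyl)phenyl]methyl}-8-methoxy-3-methyl-1H-isochromen-1-one | COCc1cc(O)cc(OC)c1Cc1c(O)cc(OC)c2c(=O)oc(C)cc12 | target

**Step count**

Total step count: 12
Longest linear sequence: 9 steps (steps 1, 2, 3, 4, 5, 8, 9, 11, 12)

**Steps most likely to fail**

1. **Step 11.**
   - What may go wrong: metalation at the crowded C4a–H may be slow. Thermal O-alkylation of the carboxylate by the protonated ylide, or protodecarboxylation of the electron-rich acid under heat and silver, could then overtake the C–H coupling.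
   - Fallback (annulation before fragment coupling): it sets out from 12 and comes back at 21.
   - Saponification of 12 (LiOH, THF/MeOH/H2O) gives 4-(benzyloxy)-5-bromo-2-methoxybenzoic acid F1.
   - The same rhodium-catalysed annulation with 19 then meets a C–H bond flanked only by bromine, which is smaller than the diarylmethyl group and acidifies the neighbouring C–H. This gives 6-(benzyloxy)-5-bromo-8-methoxy-3-methyl-1H-isochromen-1-one F2.
   - Negishi coupling of F2 with zinc reagent 13 (Pd(OAc)2, SPhos, THF) forms the C5–CH2 bond last and gives 21.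

2. **Step 2.**
   - What may go wrong: the aldol closure may lose out to hydrolysis of the enol ether, retro-Claisen cleavage of the 1,3-diketone in aqueous base, or decarboxylation on acidification.
   - Fallback (dioxinone-based late aromatisation): it sets out from 2 and comes back at 7.
   - Commercial 2,2,6-trimethyl-4H-1,3-dioxin-4-one is acetylated through its lithium dienolate (LiN(SiMe3)2, acetyl chloride, THF, −78 °C) to 2,2-dimethyl-6-(2-oxopropyl)-4H-1,3-dioxin-4-one F3.
   - The dianion of F3 (LiN(iPr)2, 2.2 equiv) is acylated at the terminal carbon by 2 to give 6-(5-methoxy-2,4-dioxopentyl)-2,2-dimethyl-4H-1,3-dioxin-4-one F4.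
   - Et3N in CH2Cl2 brings about aldol aromatisation to 7-hydroxy-5-(methoxymethyl)-2,2-dimethyl-4H-1,3-benzodioxin-4-one F5. Here the ortho oxygen and the carboxyl group are tied up in the acetonide, and only the para phenol is free.
   - Benzylation (BnBr, K2CO3) gives 7-(benzyloxy)-5-(methoxymethyl)-2,2-dimethyl-4H-1,3-benzodioxin-4-one F6.
   - LiAlH4 reduces F6 to 5-(benzyloxy)-2-(hydroxymethyl)-3-(methoxymethyl)phenol F7.
   - Selective methylation of the far more acidic phenol (MeI, K2CO3, acetone, rt) gives 7.

3. **Step 12.**
   - What may go wrong: over-reduction, either by hydrogenolysis of the benzylic C–OMe bond of ring C or by saturation of the C3–C4 double bond before both benzyl ethers are gone.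
   - Fallback (acidolysis in place of reduction): it sets out from 21 and comes back at 22.
   - The benzyl groups are removed with trifluoroacetic acid and pentamethylbenzene as cation scavenger at room temperature.
   - Aryl benzyl ethers are cleaved under these conditions, whereas benzylic alkyl ethers without ortho or para donor groups, the lactone and the aryl methyl ethers should persist.
   - No new compound lies on this path.

**Further compounds**

F1 | step 11 | 4-(benzyloxy)-5-bromo-2-methoxybenzoic acid | OC(=O)c1cc(Br)c(OCc2ccccc2)cc1OC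
F2 | step 11 | 6-(benzyloxy)-5-bromo-8-methoxy-3-methyl-1H-isochromen-1-one | COc1cc(OCc2ccccc2)c(Br)c2cc(C)oc(=O)c12
F3 | step 2 | 2,2-dimethyl-6-(2-oxopropyl)-4H-1,3-dioxin-4-one | CC(=O)CC1=CC(=O)OC(C)(C)O1
F4 | step 2 | 6-(5-methoxy-2,4-dioxopentyl)-2,2-dimethyl-4H-1,3-dioxin-4-one | COCC(=O)CC(=O)CC1=CC(=O)OC(C)(C)O1
F5 | step 2 | 7-hydroxy-5-(methoxymethyl)-2,2-dimethyl-4H-1,3-benzodioxin-4-one | COCc1cc(O)cc2OC(C)(C)OC(=O)c12
F6 | step 2 | 7-(benzyloxy)-5-(methoxymethyl)-2,2-dimethyl-4H-1,3-benzodioxin-4-one | COCc1cc(OCc3ccccc3)cc2OC(C)(C)OC(=O)c12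
F7 | step 2 | 5-(benzyloxy)-2-(hydroxymethyl)-3-(methoxymethyl)phenol | COCc1cc(OCc2ccccc2)cc(O)c1CO
F0 | step 12 | none | none
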